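**Retrosynthetic overview**

- The target is opened at its two formyl groups (twofold Vilsmeier–Haack formylation of ring A, last step) and then at the H–C5 and Ph–C1' bonds, which come from adding a proton and a phenyl nucleophile across C5=C1' of a 2H-chromene.
- Key disconnection: ring B is cut at O–C4 and at aryl–C1', giving phloroglucinol and a ring-C enal whose aldehyde carbon is C1' and whose methyl-bearing β-carbon is C4 (condensation, then oxa-6π closure).
- The enal comes from the C4=C5 enol triflate (palladium formylation), this from the C4(12)-methylene C5-ketone (conjugate reduction with enolate trapping), and this from caryophyllene oxide (base isomerisation, oxidation).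
- Ring order: rings C and D are carried in from (−)-β-caryophyllene and ring A from phloroglucinol; ring B is the only ring that is built.
- Feature on which the strategy rests: ring B is tied to ring A by exactly two bonds, O–C4 and aryl–C1', which flank C5. The unit C1'–C5–C4 with oxygen on the methyl-bearing C4 is the imprint of a phloroglucinol (carbon and oxygen nucleophile) on an enal.

Key step: step 6

Numbering: caryophyllane numbering (C12 = methyl on C4, C13 = methylene carbon on C8, C1' = benzylic carbon); ring A arene, ring B pyran, ring C nine-membered ring, ring D cyclobutane.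

Assumption: the conjugate reduction is taken to give the ring-cis C4=C5 enolate (C3 and C6 on the same side, oxygen cis to the new methyl group), and this geometry is drawn for the enolate, the triflate and the enal; the ring-trans isomer would enter the key step in the same way and give a chromene of the same constitution.

**Route**

Step 1
Reactants: 1 (−)-β-caryophyllene
Product: 2 (−)-caryophyllene oxide [(1R,4R,5R,9S)-4,5-epoxycaryophyll-8(13)-ene]
Conditions: mCPBA (1.0 equiv), CH2Cl2, 0 °C
Reagents that add atoms: mCPBA, O=C(OO)c1cccc(Cl)c1
Why: Prilezhaev epoxidation, which should take place only at the strained trans-trisubstituted C4=C5 bond and leave C8=C13 alone; the configuration of the epoxide carbons (outer-face attack) has no bearing on later stereochemistry because C4 becomes sp2 in step 2 and C5 in step 3.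

Step 2
Reactants: 2 (−)-caryophyllene oxide
Product: 3 (1R,5R,9S)-caryophylla-4(12),8(13)-dien-5-ol
Conditions: LiNEt2 (2.5 equiv; from Et2NH and n-BuLi), Et2O, 0 °C to reflux; then H2O
Reagents that add atoms: none
Why: Lithium-amide-promoted isomerisation of an epoxide to an allylic alcohol (syn β-elimination): the base should remove a proton from the least substituted β-carbon, the C4 methyl group C12, so that C4=C12 forms while the oxygen stays on C5, and a C3=C4 regioisomer, should it form, carries the same C5 hydroxyl and would converge at the enolate of step 4.

Step 3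
Reactants: 3 (1R,5R,9S)-caryophylla-4(12),8(13)-dien-5-ol
Product: 4 (1R,9S)-caryophylla-4(12),8(13)-dien-5-one
Conditions: Dess–Martin periodinane (1.2 equiv), CH2Cl2, 0 °C to rt
Reagents that add atoms: none
Why: Dess–Martin oxidation of the secondary allylic alcohol under nearly neutral conditions, which should give the α-methylene ketone without migration of either exocyclic alkene.

Step 4
Reactants: 4 (1R,9S)-caryophylla-4(12),8(13)-dien-5-one
Product: 6 (1R,9S)-caryophylla-4,8(13)-dien-5-yl trifluoromethanesulfonate (ring-cis C4=C5), via lithium enolate 5 (not isolated)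
Conditions: LiBH(s-Bu)3 (1.1 equiv), THF, −78 °C; then PhNTf2 (1.3 equiv), −78 °C to rt; then H2O
Reagents that add atoms: N-phenylbis(trifluoromethanesulfonimide) (PhNTf2), O=S(=O)(N(c1ccccc1)S(=O)(=O)C(F)(F)F)C(F)(F)F
Why: Conjugate reduction with enolate trapping: hydride adds to the unhindered C12 terminus of the α-methylene ketone, which makes C12 the C4 methyl group and produces the C4=C5 enolate 5 regiospecifically (the C5=C6 enolate cannot arise), and O-sulfonylation by PhNTf2 fixes it as the tetrasubstituted enol triflate.

Step 5
Reactants: 6 (1R,9S)-caryophylla-4,8(13)-dien-5-yl trifluoromethanesulfonate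
Product: 7 ring-C enal (1R,9S)-caryophylla-4,8(13)-diene-5-carbaldehyde (ring-cis C4=C5; CHO cis to the C4 methyl; aldehyde carbon = C1')
Conditions: Pd(OAc)2 (5 mol %), dppp (5 mol %), CO (1 atm), Et3SiH (2 equiv), Et3N (2.5 equiv), DMF, 70 °C
Reagents that add atoms: carbon monoxide, [C-]#[O+]
Why: Palladium-catalysed reductive carbonylation (formylation) of an enol triflate: oxidative addition of C5–OTf to zerovalent palladium, CO insertion and cleavage of the acylpalladium by the silane should give the aldehyde with position and geometry of C4=C5 unchanged, and the aldehyde carbon becomes C1'.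

Step 6
Reactants: 7 ring-C enal; 8 phloroglucinol (4 equiv)
Product: 10 (1R,4R,9S)-5,7-dihydroxy-2H-chromene fused to ring C (O on C4; C5=C1'), via o-quinone methide 9 (not isolated)
Conditions: ethylenediammonium diacetate (20 mol %), 1,4-dioxane–toluene, 100 °C, argon
Reagents that add atoms: none
Why: The diammonium salt converts the aldehyde of 7 into an iminium ion, a ring carbon of phloroglucinol adds to C1' (conjugate addition is shut off because the β-carbon C4 is fully substituted), and loss of the amine gives the o-quinone methide 9, a 1-oxatriene O=C(ring A)–C=C1'–C5=C4. The closest known reaction type is the amine-salt-mediated formal [3+3] annulation of phloroglucinols and resorcinols with β,β-disubstituted enals to 2,2-disubstituted 2H-chromenes; 7 differs in carrying a further α-substituent (C6). Ring B closes by thermal disrotatory oxa-6π electrocyclisation of 9 in its s-cis conformer about C1'–C5, which forms O–C4 and restores the aromaticity of ring A. C4 is the only new stereocentre and is controlled by the conformation of ring C, biased by the trans-fused cyclobutane at C1/C9: the oxygen is expected to add to the outer face of the ring-cis C4=C5 bond, the face not covered by the transannular part of ring C, and at this temperature retro-6π opening back to 9 should let the ratio drift toward the more stable C4 epimer; the configuration drawn is the expected one and is not proven. The step needs mono-annulation, which the excess of phloroglucinol secures, and it has no regiochemical question because the three ring carbons of phloroglucinol are equivalent.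

Step 7
Reactants: 10 chromene
Product: 13 (1R,4R,5S,9S,1'R)-4-phenylchroman-5,7-diol fused to ring C (H5 trans to the C4 methyl; phenyl trans to C6), via benzylic chloride 11 (not isolated), via o-quinone methide 12 (not isolated)
Conditions: HCl (1.0 equiv, 2 M in Et2O), CH2Cl2, −78 °C; then cannulated into PhMgBr (6 equiv), THF, −78 to 0 °C; then H2O
Reagents that add atoms: phenylmagnesium bromide, Br[Mg]c1ccccc1
Why: Markovnikov hydrochlorination followed by Grignard 1,4-addition to an o-quinone methide released from an o-hydroxybenzylic chloride: the proton goes to C5 because the C1' cation is stabilised by the three oxygen donors of ring A (the isolated C8=C13 bond is far less basic), axial protonation anti to the pseudoaxial C4 methyl sets H5 trans to that methyl so that ring C leaves ring B through two equatorial bonds, the first equivalents of PhMgBr deprotonate the phenols and expel chloride to give 12, and phenyl then adds to C1' on the face away from the axial C4 methyl, which is the face trans to C6.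

Step 8
Reactants: 13 4-phenylchroman-5,7-diol
Product: 15 target CNP0253700.4, via bis(iminium) salt 14 (not isolated)
Conditions: POCl3 (6 equiv), DMF (10 equiv), EtOAc, 0 °C to rt; then H2O, rt
Reagents that add atoms: N,N-dimethylformamide, CN(C)C=O; water, O
Why: Twofold Vilsmeier–Haack formylation: the two unsubstituted carbons of ring A, each ortho or para to all three oxygen donors, should be attacked by the chloroiminium ion far faster than the 1,1-disubstituted C8=C13 alkene, the second formylation being helped by excess reagent, and hydrolysis of 14 releases both aldehydes.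

**Compound list**

1 | (−)-β-caryophyllene | C=C1CC/C=C(C)/CC[C@@H]2[C@@H]1CC2(C)C | starting material
2 | (−)-caryophyllene oxide, (1R,4R,5R,9S)-4,5-epoxycaryophyll-8(13)-ene | C=C1CC[C@H]2O[C@]2(C)CC[C@@H]3[C@@H]1CC3(C)C | intermediate
3 | (1R,5R,9S)-caryophylla-4(12),8(13)-dien-5-ol | C=C1CC[C@@H](O)C(=C)CC[C@@H]2[C@@H]1CC2(C)C | intermediate
4 | (1R,9S)-caryophylla-4(12),8(13)-dien-5-one | C=C1CCC(=O)C(=C)CC[C@@H]2[C@@H]1CC2(C)C | intermediate
5 | lithium (1R,9S)-caryophylla-4,8(13)-dien-5-olate, ring-cis C4=C5 (not isolated) | C=C1CC/C([O-])=C(C)\CC[C@@H]2[C@@H]1CC2(C)C.[Li+] | intermediate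
6 | (1R,9S)-caryophylla-4,8(13)-dien-5-yl trifluoromethanesulfonate, ring-cis C4=C5 | C=C1CC/C(OS(=O)(=O)C(F)(F)F)=C(C)\CC[C@@H]2[C@@H]1CC2(C)C | intermediate
7 | ring-C enal, (1R,9S)-caryophylla-4,8(13)-diene-5-carbaldehyde, ring-cis C4=C5, aldehyde carbon = C1' | C=C1CC/C(C=O)=C(C)\CC[C@@H]2[C@@H]1CC2(C)C | intermediate
8 | phloroglucinol (benzene-1,3,5-triol) | Oc1cc(O)cc(O)c1 | starting material
9 | o-quinone methide from 7 and 8: 3,5-dihydroxy-6-(terpenylmethylidene)cyclohexa-2,4-dien-1-one, C1'=C(ring A), C5=C4 retained (not isolated) | C=C1CC/C(C=C3C(=O)C=C(O)C=C3O)=C(C)\CC[C@@H]2[C@@H]1CC2(C)C | intermediate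
10 | (1R,4R,9S)-5,7-dihydroxy-2H-chromene fused to ring C, O on C4, C5=C1' | C=C1CCC2=Cc3c(O)cc(O)cc3O[C@]2(C)CC[C@@H]2[C@@H]1CC2(C)C | intermediate
11 | C1' chloride of 10 (4-chlorochroman-5,7-diol, H5 trans to the C4 methyl, both C1' epimers; not isolated) | C=C1CC[C@H]2C(Cl)c3c(O)cc(O)cc3O[C@]2(C)CC[C@@H]2[C@@H]1CC2(C)C | intermediate
12 | o-quinone methide from 11 by loss of HCl, C1'=C(ring A), C5 sp3 (shown in neutral form; not isolated) | C=C1CC[C@H]2C=C3C(=O)C=C(O)C=C3O[C@]2(C)CC[C@@H]2[C@@H]1CC2(C)C | intermediate
13 | (1R,4R,5S,9S,1'R)-4-phenylchroman-5,7-diol fused to ring C | C=C1CC[C@H]2[C@H](c3ccccc3)c3c(O)cc(O)cc3O[C@]2(C)CC[C@@H]2[C@@H]1CC2(C)C | intermediate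
14 | bis(dimethyliminium) bis(dichlorophosphate) of 15 (not isolated) | C=C1CC[C@H]2[C@H](c3ccccc3)c3c(O)c(C=[N+](C)C)c(O)c(C=[N+](C)C)c3O[C@]2(C)CC[C@@H]2[C@@H]1CC2(C)C.[O-]P(=O)(Cl)Cl.[O-]P(=O)(Cl)Cl | intermediate
15 | CNP0253700.4, (1R,4R,5S,9S,1'R)-6,8-diformyl-4-phenylchroman-5,7-diol fused to ring C | C=C1CC[C@H]2[C@H](c3ccccc3)c3c(O)c(C=O)c(O)c(C=O)c3O[C@]2(C)CC[C@@H]2[C@@H]1CC2(C)C | target

**Step count and risks**

Total step count: 8. Longest linear sequence: 8 steps (1 to 15); phloroglucinol 8 enters at step 6.

Steps most likely to fail:

1. Step 6 (key step). Carbon–carbon bond formation may stall, because iminium formation and attack at the α-branched aldehyde of a tetrasubstituted enal are slow. Retro-condensation, a second annulation on the product, or a 1,7-hydrogen shift in 9 could then take over. The oxygen may also close on the other face of C4=C5 and give the C4 epimer. Fallback, setting out from 7 and 8 and coming back at 10: phloroglucinol 8 would be converted with MOMCl and iPr2NEt into 1,3,5-tris(methoxymethoxy)benzene F1. Directed ortho-lithiation (n-BuLi, THF, 0 °C) would give 2,4,6-tris(methoxymethoxy)phenyllithium F2, which adds 1,2 to the aldehyde of 7 at −78 °C to give the benzylic allylic carbinol F3 as a mixture of C1' epimers. p-TsOH (cat.) in MeOH at 40 °C would then remove the three MOM groups and dehydrate the carbinol to the o-quinone methide 9, which closes to 10. This replaces the reversible condensation by an irreversible organolithium addition and leaves only the electrocyclisation to the thermal step. It does not change the face of closure; if that proves wrong, the cycloaddition described under step 7 is the way round it.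

2. Step 7. Four processes compete with the intended one:
   - protonation of C5 on the methyl-bearing face, which gives the cis ring fusion;
   - loss of HCl from 11, or deprotonation of 12 at C5, back to 10;
   - capture of the C1' cation by the C8=C13 alkene across ring C;
   - Friedel–Crafts attack of ring A of a second molecule on the cation.

   Fallback, setting out from 1 and 8 and coming back at 15: phloroglucinol 8 would be diformylated (POCl3, DMF; then H2O) to 2,4,6-trihydroxyisophthalaldehyde F4. Heating F4 with benzaldehyde and caryophyllene 1 in water would generate, by Knoevenagel condensation, the benzylidene o-quinone methide F5, which adds across C4=C5 of 1 in an inverse-demand hetero-Diels–Alder reaction, a known reaction type for o-quinone methides and strained alkenes. Suprafacial addition to the E alkene fixes H5 trans to the C4 methyl by construction. The face of 1 that is attacked and the endo or exo orientation of phenyl then decide which diastereomers form, so 15 would have to be separated from its isomers.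

3. Step 5. The silane may reduce the alkenylpalladium intermediate before CO inserts at the hindered tetrasubstituted carbon (hydrodetriflation), or palladium hydride may move the C8=C13 alkene. Fallback, setting out from 6 and coming back at 7: methoxycarbonylation (Pd(OAc)2, PPh3, CO 1 atm, MeOH, Et3N, DMF, 60 °C) would give the methyl ester F6. Reduction with i-Bu2AlH (2.2 equiv, CH2Cl2, −78 °C) would give the allylic alcohol F7, and MnO2 (CH2Cl2, rt) would oxidise it to 7. No hydride source is present in the carbonylation, so reduction of the triflate cannot compete.

Further compounds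
F1 | step 6 | 1,3,5-tris(methoxymethoxy)benzene | COCOc1cc(OCOC)cc(OCOC)c1
F2 | step 6 | 2,4,6-tris(methoxymethoxy)phenyllithium | [Li]c1c(OCOC)cc(OCOC)cc1OCOC
F3 | step 6 | carbinol from F2 and 7, C1'(OH) bearing the tris(methoxymethoxy)phenyl group, ring-cis C4=C5, both C1' epimers | C=C1CC/C(C(O)c3c(OCOC)cc(OCOC)cc3OCOC)=C(C)\CC[C@@H]2[C@@H]1CC2(C)C
F4 | step 7 | 2,4,6-trihydroxyisophthalaldehyde | O=Cc1c(O)cc(O)c(C=O)c1O
F5 | step 7 | 6-benzylidene-2,4-diformyl-3,5-dihydroxycyclohexa-2,4-dien-1-one (o-quinone methide, formed in the flask) | O=CC1=C(O)C(C=O)=C(O)C(=Cc2ccccc2)C1=O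
F6 | step 5 | methyl (1R,9S)-caryophylla-4,8(13)-diene-5-carboxylate, ring-cis C4=C5 | C=C1CC/C(C(=O)OC)=C(C)\CC[C@@H]2[C@@H]1CC2(C)C
F7 | step 5 | (1R,9S)-5-(hydroxymethyl)caryophylla-4,8(13)-diene, ring-cis C4=C5 | C=C1CC/C(CO)=C(C)\CC[C@@H]2[C@@H]1CC2(C)C
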